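**Retrosynthetic overview**
1. Last operation: the arene and the δ-lactone of the ether-bearing half are built together by a Diels–Alder/aromatisation/lactonisation cascade of a 2-methoxy Chan-type bis(silyloxy)diene onto an aryl propargyl ether ynoate; the same acidic finish removes the MOM and acetate groups.
2. The aryl propargyl ether comes from a Mitsunobu reaction (inversion, sets the 4S ether center) between the 6-OH of the finished hydroxy-lactone half (as its C4 acetate) and a syn γ-hydroxy ynoate.
3. The hydroxy-lactone half comes from the same two-ring cascade, using the C4 acetate of that γ-hydroxy ynoate; the acetate forces six-ring lactonisation and keeps C4–O inert in the Mitsunobu step.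
4. The γ-hydroxy ynoate comes from chelation-controlled addition of metallated methyl propiolate to MOM-protected (R)-lactaldehyde (from methyl (R)-lactate); the diene comes from methyl methoxyacetate.
5. Ring order: arene + lactone of the hydroxy half, then the ether bond, then arene + lactone of the ether-bearing half.

Assumption: unit A is the half whose C4 carries the aryl ether, unit B the half with the free C4 hydroxyl; read from the SMILES, unit A is (3R,4S) (3,4-trans) and unit B is (3R,4R) (3,4-cis).

**Route**

Step 1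
Reactants: 1 methyl methoxyacetate
Product: 2 methyl 2-methoxy-3-oxobutanoate (racemic at C2)
Conditions: LiN(SiMe3)2 (2.0 equiv), 1 (2.0 equiv), THF, −78 °C; AcCl (1.0 equiv), −78 °C; 1 M HCl
Reagents that add atoms: acetyl chloride, CC(=O)Cl
Why: Rathke-type crossed Claisen C-acylation, in which the lithium enolate of 1 attacks acetyl chloride and the second equivalent of enolate takes up the acidic proton of the β-ketoester as it forms, which stops double acylation; the racemic C2 center is erased in step 2.

Step 2
Reactants: 2 methyl 2-methoxy-3-oxobutanoate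
Product: 4 1,2-dimethoxy-1,3-bis(trimethylsilyloxy)buta-1,3-diene, via mono silyl enol ether 3 (not isolated)
Conditions: TMSOTf (2.2 equiv), Et3N (2.5 equiv), Et2O, 0 °C → rt; pentane extraction, used crude
Reagents that add atoms: trimethylsilyl trifluoromethanesulfonate (TMSOTf), C[Si](C)(C)OS(=O)(=O)C(F)(F)F
Why: Chan-type bis(silyloxy)diene synthesis by two soft enolisations, where TMSOTf/Et3N first O-silylates the ketone enol to 3 and then, with the ester carbonyl activated by the silyl triflate, the γ-methyl group is deprotonated vinylogously to the ketene-acetal diene; no stereocenter is involved.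

Step 3
Reactants: 5 methyl (R)-lactate
Product: 6 methyl (R)-2-(methoxymethoxy)propanoate
Conditions: MOMCl (1.5 equiv), i-Pr2NEt (2 equiv), CH2Cl2, 0 °C → rt
Reagents that add atoms: chloromethyl methyl ether (MOMCl), COCCl
Why: Amine-mediated O-alkylation of the secondary alcohol by the reactive α-chloro ether (MOM acetal formation) under non-epimerising conditions, so the (R) center of the lactate is retained.

Step 4
Reactants: 6 methyl (R)-2-(methoxymethoxy)propanoate
Product: 7 (R)-2-(methoxymethoxy)propanal
Conditions: i-Bu2AlH (1.05 equiv), CH2Cl2, −78 °C; MeOH, then aq. potassium sodium tartrate KNaC4H4O6; used at once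
Reagents that add atoms: none
Why: Partial ester reduction, in which the aluminium hemiacetal is stable at −78 °C and releases the aldehyde only on work-up, so there is no over-reduction and the α-center is kept because the aldehyde is used cold and without storage.

Step 5
Reactants: 7 (R)-2-(methoxymethoxy)propanal; 8 methyl propiolate
Product: 11 methyl (4R,5R)-4-hydroxy-5-(methoxymethoxy)hex-2-ynoate, via lithium acetylide LiC≡CCO2Me 9 (not isolated), via bromozinc acetylide BrZnC≡CCO2Me 10 (not isolated)
Conditions: 8, LiN(SiMe3)2, Et2O/toluene, −78 °C; ZnBr2 (1.2 equiv), −78 °C; then 7, −78 → 0 °C; H2O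
Reagents that add atoms: none
Why: Chelation-controlled (Cram chelate) 1,2-addition of an alkynylzinc halide, in which zinc bridges the aldehyde oxygen and the MOM ether oxygen in a five-membered chelate and the acetylide adds to the face anti to the methyl group, giving the syn (4R,5R) alcohol (expected dr ≥ 8:1, minor epimer removed by chromatography).

Step 6
Reactants: 11 methyl (4R,5R)-4-hydroxy-5-(methoxymethoxy)hex-2-ynoate
Product: 12 methyl (4R,5R)-4-acetoxy-5-(methoxymethoxy)hex-2-ynoate
Conditions: Ac2O (1.5 equiv), pyridine, CH2Cl2, 0 °C → rt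
Reagents that add atoms: acetic anhydride, CC(=O)OC(C)=O
Why: Standard O-acylation that touches no stereocenter; the acetate masks the C4 oxygen so that later only the C5 oxygen can lactonise (six-membered ring, no phthalide) and unit B carries no free alcohol into the Mitsunobu step.

Step 7
Reactants: 12 methyl (4R,5R)-4-acetoxy-5-(methoxymethoxy)hex-2-ynoate; 4 1,2-dimethoxy-1,3-bis(trimethylsilyloxy)buta-1,3-diene
Product: 15 (3R,4R)-6,8-dihydroxy-7-methoxy-3-methyl-1-oxo-3,4-dihydro-1H-isochromen-4-yl acetate, via Diels–Alder cycloadduct 13 (not isolated), via aromatised methyl benzoate 14 (not isolated)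
Conditions: 4 (3 equiv), toluene, 100 °C, 24 h; then TFA/CH2Cl2 (1:4), n-PrSH (3 equiv), 0 °C → rt
Reagents that add atoms: none
Why: Diels–Alder/aromatisation/lactonisation cascade of a Chan-type diene with an alkynoate, in which the CH2 terminus of 4 bonds to the β-carbon and the ketene-acetal carbon to the α-carbon of the ynoate, so that acid-induced loss of methanol and the silyl groups gives the 6-OH/7-OMe/8-OH arene, TFA with thiol trapping removes the MOM group (the acetate is stable to it) and the freed C5 hydroxyl closes the δ-lactone onto the ortho ester, both stereocenters of 12 being carried through unchanged.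

Step 8
Reactants: 15 (3R,4R)-6,8-dihydroxy-7-methoxy-3-methyl-1-oxo-3,4-dihydro-1H-isochromen-4-yl acetate; 11 methyl (4R,5R)-4-hydroxy-5-(methoxymethoxy)hex-2-ynoate
Product: 16 methyl (4S,5R)-4-{[(3R,4R)-4-acetoxy-8-hydroxy-7-methoxy-3-methyl-1-oxo-3,4-dihydro-1H-isochromen-6-yl]oxy}-5-(methoxymethoxy)hex-2-ynoate
Conditions: PPh3 (1.5 equiv), DIAD (1.5 equiv), THF, 0 °C (betaine preformed); 15, then 11 (1.3 equiv) added slowly, 0 °C → rt
Reagents that add atoms: none
Why: Mitsunobu etherification, in which the non-chelated 6-OH para to the lactone carbonyl is the most acidic phenol and the only one that reacts, and it displaces the propargylic oxyphosphonium group by SN2 with inversion, turning (4R) into the (4S) aryl ether that becomes C4 of unit A; the preformed betaine and slow addition of 11 keep free PPh3 away from the ynoate.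

Step 9
Reactants: 16 methyl (4S,5R)-4-{[(3R,4R)-4-acetoxy-8-hydroxy-7-methoxy-3-methyl-1-oxo-3,4-dihydro-1H-isochromen-6-yl]oxy}-5-(methoxymethoxy)hex-2-ynoate; 4 1,2-dimethoxy-1,3-bis(trimethylsilyloxy)buta-1,3-diene
Product: 19 (3R,4R)-6-{[(3R,4S)-6,8-dihydroxy-7-methoxy-3-methyl-1-oxo-3,4-dihydro-1H-isochromen-4-yl]oxy}-4,8-dihydroxy-7-methoxy-3-methyl-3,4-dihydro-1H-isochromen-1-one, via Diels–Alder cycloadduct 17 (not isolated), via aromatised methyl benzoate 18 (not isolated)
Conditions: 4 (4 equiv, the free phenol consumes part of it), toluene, 100 °C, 36 h; then 1.25 M HCl in MeOH, 40 °C, 24 h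
Reagents that add atoms: none
Why: The same Diels–Alder/aromatisation/lactonisation cascade, now as the last operation, builds the arene and lactone of unit A around the finished ether stereocenter with the regiochemistry of step 7, and methanolic HCl in the same pot removes the silyl groups, the MOM ether (as dimethoxymethane) and the acetate (acid transesterification) and closes the lactone, without base so that neither the trans ether of unit A nor the cis hydroxy lactone of unit B can epimerise or contract to a phthalide.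

**Compound list**
1 | methyl methoxyacetate | COCC(=O)OC | starting material
2 | methyl 2-methoxy-3-oxobutanoate | CC(=O)C(OC)C(=O)OC | intermediate
3 | methyl 2-methoxy-3-(trimethylsilyloxy)but-2-enoate (mono silyl enol ether) | CC(O[Si](C)(C)C)=C(OC)C(=O)OC | intermediate
4 | 1,2-dimethoxy-1,3-bis(trimethylsilyloxy)buta-1,3-diene | C=C(O[Si](C)(C)C)C(OC)=C(OC)O[Si](C)(C)C | intermediate
5 | methyl (R)-lactate | C[C@@H](O)C(=O)OC | starting material
6 | methyl (R)-2-(methoxymethoxy)propanoate | C[C@@H](OCOC)C(=O)OC | intermediate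
7 | (R)-2-(methoxymethoxy)propanal | C[C@@H](OCOC)C=O | intermediate
8 | methyl propiolate | C#CC(=O)OC | starting material
9 | lithium acetylide LiC≡CCO2Me (methyl 3-lithiopropiolate) | [Li]C#CC(=O)OC | intermediate
10 | bromozinc acetylide BrZnC≡CCO2Me | Br[Zn]C#CC(=O)OC | intermediate
11 | methyl (4R,5R)-4-hydroxy-5-(methoxymethoxy)hex-2-ynoate | COC(=O)C#C[C@@H](O)[C@@H](C)OCOC | intermediate
12 | methyl (4R,5R)-4-acetoxy-5-(methoxymethoxy)hex-2-ynoate | COC(=O)C#C[C@@H](OC(C)=O)[C@@H](C)OCOC | intermediate
13 | methyl 2-[(1R,2R)-1-acetoxy-2-(methoxymethoxy)propyl]-5,6-dimethoxy-4,6-bis(trimethylsilyloxy)cyclohexa-1,4-diene-1-carboxylate (C6 epimers) | COC(=O)C1=C([C@@H](OC(C)=O)[C@@H](C)OCOC)CC(O[Si](C)(C)C)=C(OC)C1(OC)O[Si](C)(C)C | intermediate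
14 | methyl 2-[(1R,2R)-1-acetoxy-2-(methoxymethoxy)propyl]-4,6-dihydroxy-5-methoxybenzoate | COC(=O)c1c(O)c(OC)c(O)cc1[C@@H](OC(C)=O)[C@@H](C)OCOC | intermediate
15 | (3R,4R)-6,8-dihydroxy-7-methoxy-3-methyl-1-oxo-3,4-dihydro-1H-isochromen-4-yl acetate | COc1c(O)cc2c(c1O)C(=O)O[C@H](C)[C@@H]2OC(C)=O | intermediate
16 | methyl (4S,5R)-4-{[(3R,4R)-4-acetoxy-8-hydroxy-7-methoxy-3-methyl-1-oxo-3,4-dihydro-1H-isochromen-6-yl]oxy}-5-(methoxymethoxy)hex-2-ynoate | COC(=O)C#C[C@H](Oc1cc2c(c(O)c1OC)C(=O)O[C@H](C)[C@@H]2OC(C)=O)[C@@H](C)OCOC | intermediate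
17 | methyl 2-[(1S,2R)-1-{[(3R,4R)-4-acetoxy-8-hydroxy-7-methoxy-3-methyl-1-oxo-3,4-dihydro-1H-isochromen-6-yl]oxy}-2-(methoxymethoxy)propyl]-5,6-dimethoxy-4,6-bis(trimethylsilyloxy)cyclohexa-1,4-diene-1-carboxylate (C6 epimers) | COC(=O)C1=C([C@H](Oc2cc3c(c(O)c2OC)C(=O)O[C@H](C)[C@@H]3OC(C)=O)[C@@H](C)OCOC)CC(O[Si](C)(C)C)=C(OC)C1(OC)O[Si](C)(C)C | intermediate
18 | methyl 2-[(1S,2R)-1-{[(3R,4R)-4-acetoxy-8-hydroxy-7-methoxy-3-methyl-1-oxo-3,4-dihydro-1H-isochromen-6-yl]oxy}-2-(methoxymethoxy)propyl]-4,6-dihydroxy-5-methoxybenzoate | COC(=O)c1c(O)c(OC)c(O)cc1[C@H](Oc1cc2c(c(O)c1OC)C(=O)O[C@H](C)[C@@H]2OC(C)=O)[C@@H](C)OCOC | intermediate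
19 | (3R,4R)-6-{[(3R,4S)-6,8-dihydroxy-7-methoxy-3-methyl-1-oxo-3,4-dihydro-1H-isochromen-4-yl]oxy}-4,8-dihydroxy-7-methoxy-3-methyl-3,4-dihydro-1H-isochromen-1-one | COc1c(O)cc2c(c1O)C(=O)O[C@H](C)[C@H]2Oc1cc2c(c(O)c1OC)C(=O)O[C@H](C)[C@@H]2O | target

**Count**
Total steps: 9. Longest linear sequence: 7 steps (5 → 6 → 7 → 11 → 12 → 15 → 16 → 19, steps 3 to 9).

**Three steps most likely to fail**

Step 9. The thermal cycloaddition has to take place on a hindered, γ,δ-dioxygenated ynoate that already carries all of unit B, and the acidic finish must remove three kinds of masking groups without solvolysing the benzylic C–O bonds. Fallback (sets out from 15, comes back at 19): give up the ether-first order and etherify at the lactone stage. Acid methanolysis of 15 (HCl/MeOH, rt) gives the triol (3R,4R)-4,6,8-trihydroxy-7-methoxy-3-methyl-3,4-dihydro-1H-isochromen-1-one F5. F5 is added slowly to preformed PPh3/DIAD betaine in the presence of a four- to five-fold excess of 15, which has no free alcohol, outcompetes the phenols of F5 and is recovered. SN2 inversion at the benzylic C4 of F5 gives the mono-acetate (3R,4R)-6-{[(3R,4S)-6,8-dihydroxy-7-methoxy-3-methyl-1-oxo-3,4-dihydro-1H-isochromen-4-yl]oxy}-8-hydroxy-7-methoxy-3-methyl-1-oxo-3,4-dihydro-1H-isochromen-4-yl acetate F6. Mild acid methanolysis of F6 gives 19. This route risks elimination to the isocoumarin and some oligomer.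

Step 8. A γ-hydroxy ynoate under Mitsunobu conditions can suffer phosphine addition to the triple bond, redox isomerisation to the γ-oxo enoate, or oxa-Michael addition of the phenoxide. Fallback (sets out from 7 and 15, comes back at 16): make the ether on a terminal alkyne and add the ester afterwards. Chelation-controlled addition of HC≡CMgBr to 7 in the presence of ZnBr2 gives (3R,4R)-4-(methoxymethoxy)pent-1-yn-3-ol F3. A Mitsunobu reaction of F3 with 15 (terminal propargylic alcohols are robust substrates) gives, with inversion, (3R,4R)-8-hydroxy-7-methoxy-6-{[(3S,4R)-4-(methoxymethoxy)pent-1-yn-3-yl]oxy}-3-methyl-1-oxo-3,4-dihydro-1H-isochromen-4-yl acetate F4. Oxidative methoxycarbonylation of the terminal alkyne (PdCl2 cat., CuCl2, NaOAc, CO 1 atm, MeOH, rt) then gives 16.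

Step 5. The zinc acetylide of a propiolate is a weak nucleophile, and the syn selectivity depends on a clean chelate. Fallback (sets out from 7, comes back at 11): set the carbinol center by reagent-controlled ketone reduction instead of C–C bond formation. Addition of lithium acetylide 9 to 7 without zinc (THF, −78 °C) gives 11 mixed with its epimer methyl (4S,5R)-4-hydroxy-5-(methoxymethoxy)hex-2-ynoate F1. Dess–Martin oxidation of the mixture converges both epimers on the ynone methyl (5R)-5-(methoxymethoxy)-4-oxohex-2-ynoate F2. Midland reduction of F2 with (S)-Alpine-Borane (from (−)-α-pinene and 9-BBN) should deliver hydride to the face that gives (4R) and return 11.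

**Further compounds**
F1 | step 5 | methyl (4S,5R)-4-hydroxy-5-(methoxymethoxy)hex-2-ynoate | COC(=O)C#C[C@H](O)[C@@H](C)OCOC
F2 | step 5 | methyl (5R)-5-(methoxymethoxy)-4-oxohex-2-ynoate | COC(=O)C#CC(=O)[C@@H](C)OCOC
F3 | step 8 | (3R,4R)-4-(methoxymethoxy)pent-1-yn-3-ol | C#C[C@@H](O)[C@@H](C)OCOC
F4 | step 8 | (3R,4R)-8-hydroxy-7-methoxy-6-{[(3S,4R)-4-(methoxymethoxy)pent-1-yn-3-yl]oxy}-3-methyl-1-oxo-3,4-dihydro-1H-isochromen-4-yl acetate | C#C[C@H](Oc1cc2c(c(O)c1OC)C(=O)O[C@H](C)[C@@H]2OC(C)=O)[C@@H](C)OCOC
F5 | step 9 | (3R,4R)-4,6,8-trihydroxy-7-methoxy-3-methyl-3,4-dihydro-1H-isochromen-1-one | COc1c(O)cc2c(c1O)C(=O)O[C@H](C)[C@@H]2O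
F6 | step 9 | (3R,4R)-6-{[(3R,4S)-6,8-dihydroxy-7-methoxy-3-methyl-1-oxo-3,4-dihydro-1H-isochromen-4-yl]oxy}-8-hydroxy-7-methoxy-3-methyl-1-oxo-3,4-dihydro-1H-isochromen-4-yl acetate | COc1c(O)cc2c(c1O)C(=O)O[C@H](C)[C@H]2Oc1cc2c(c(O)c1OC)C(=O)O[C@H](C)[C@@H]2OC(C)=O
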